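(Readings and results were generated by integration for substances that don't exist.)

At 8.00 min we read the gamma flask, a closed stirred flask in which substrate J meets catalyst G, passes through the catalyst form D to E, and E turns to Q. The ledger runs on J, the limiting reagent: 54.9 % remains J, 36.6 % is E and 8.8 % is Q, together 100 %. D can hold at most 0.200 % of the charge, so the books close. E's share of E and Q reads 80.6 %, and winter and summer repeat this recipe and time.

| flask | J | G | remark | time |
|---|---|---|---|---|
| gamma | 0.17 M | 0.34 mM | run made earlier |  |
| eta | 0.17 M | 0.17 mM | run made earlier |  |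
| theta | 0.17 M | 0.68 mM | run made earlier |  |
| alpha | 0.34 M | 0.34 mM | run made earlier |  |
| midnight | 0.17 M (fed, over 6.40 min) | 0.34 mM | all but J at the start; J goes in evenly over 6.40 min, the run ends at 8.0 min | 8.0 min |
| noon | 0.17 M | 0.34 mM | one stirred flow tank at steady state, fed with the mixture as stated, mean residence time 8.0 min |  |
| summer | 0.17 M | 0.34 mM | a tube with plug flow, the mixed feed as stated, residence time 8.0 min | 8.0 min |
| winter | 0.17 M | 0.34 mM | everything together in a closed stirred flask, run for 8.0 min | 8.0 min |

- gamma (time / min: E / %, Q / %, J / %): 1.50: 9.4, 0.8, 90.6; 3.00: 18.2, 1.9, 80.4; 5.00: 26.4, 3.7, 69.3; 6.00: 30.4, 5.5, 63.7; 8.00: 36.6, 8.8, 54.9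
- eta (time / min: E / %, Q / %, J / %): 0.500: 2.1, 0.5, 97.6; 1.50: 4.6, 0.8, 94.8; 3.00: 8.9, 0.6, 90.7; 5.00: 13.7, 1.8, 82.7; 6.00: 17.6, 2.7, 80.1
- theta (time / min: E / %, Q / %, J / %): 0.500: 7.2, 0.1, 92.8; 1.00: 12.7, 0.5, 86.6; 2.00: 24.0, 2.2, 74.0; 3.00: 32.8, 3.5, 62.9; 6.00: 49.5, 10.1, 39.4
- alpha (time / min: E / %, Q / %, J / %): 0.500: 2.4, 0, 96.8; 1.00: 4.7, 1.1, 94.1; 2.00: 9.3, 1.2, 89.0; 3.00: 15.1, 0.8, 83.7; 6.00: 26.3, 5.1, 67.6

(scatter of a reading: 0.5 percentage points)

- the stated concentrations are those of everything mixed, before any reaction; amounts are the same in each set-up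
- reactions considered so far: J + G <-> D; D -> G + E; E <-> Q
- the feed brings no volume worth counting
- the earlier runs were made in a closed, stirred flask

1. the set-up with the highest share of E in all that became E or Q, at the outlet or at the end ("none" if the first two lie within 2 percentage points) (midnight / noon / summer / winter / none)
2. share of E in all that became E or Q, at the outlet or at the end, midnight
3. share of E in all that became E or Q, at the outlet or at the end, noon
4. share of E in all that became E or Q, at the outlet or at the end, summer
5. share of E in all that became E or Q, at the outlet or at the end, winter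

The entry we now follow lies between E and Q. Follow one molecule: as E it crosses to Q with chance f per minute, and as Q it returns with chance b per minute, so Q(t) = f∫E dt − b∫Q dt. We sum the theta readings by trapezoids, in charge-minutes. To 3.00 min, ∫E is 0.535 min and ∫Q is 0.0437 min. To 6.00 min they are 1.77 min and 0.248 min. The two equations give f = 0.0771 min⁻¹ and b = 0.143 min⁻¹. This is rough: 0.5 percentage points on the Q reading at 3.00 min moves b by 0.160 min⁻¹, more than the b we read.

We carry the resting odds of Q against E, f/b, which read 0.540. In the noon tank with residence time τ, the balance on Q gives Q/E = fτ/(1 + bτ), which is the resting odds times bτ/(1 + bτ). Our noon share is therefore 77.7 %.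

The forecast names midnight best, with midnight 85 %, noon 69.5 %, summer 80 % and winter 80 %, and holds that “the reverse step is not visible”. Our noon stands higher than its figure.

The flasks give midnight as best at 84.9 %, with noon 78.3 %, summer 80.6 % and winter 80.6 %.

    J + G ⇌ D (K = 7.80 L mol⁻¹, k = 5.80 L mol⁻¹ s⁻¹)
    D → G + E (k = 2.70 s⁻¹)
    E ⇌ Q (K = 0.500, k = 0.00130 s⁻¹)

The noon tank holds 30.3 % of E and 8.40 % of Q, a ratio of 0.277, about half of the resting odds. Those odds put the share at rest at 65.0 %, and midnight, left to 80.0 min, stands at 66.7 %.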